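**Assumption:** (R)-danshensu sodium salt, the (R)-3-(3,4-dihydroxyphenyl)-2-hydroxypropanoate, is a commercial chiral starting material. All phenols are carried as benzyl ethers and removed in the last step. The target's stereocentre is (R) (CIP, checked from the SMILES).

## Retrosynthetic overview
1. Eritrichin is the (R)-danshensate ester of 4-(3,4-dihydroxyphenyl)-6,7-dihydroxy-2-naphthoic acid. A final global hydrogenolysis of seven benzyl groups reveals a Steglich ester of naphthoic acid **8** with the benzyl-protected (R)-danshensate **11**.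
2. The only stereocentre comes from (R)-danshensu and is never touched: the ester forms at its O–H and no other step acts on it.
3. Naphthoate **7** is made by a photochemical 6π cycloaromatisation of the aryl-enyne **6**. This forms the C4–C4a bond and closes the only non-benzenoid ring.
4. Enyne **6** comes from a Sonogashira coupling of alkyne **3** with (Z)-α-bromocinnamate **5**. Both halves derive from one commercial aldehyde, **1**.

## Route

**Step 1**
Reactants: 1 (3,4-bis(benzyloxy)benzaldehyde); 2 (Bestmann–Ohira reagent, dimethyl (1-diazo-2-oxopropyl)phosphonate)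
Product: 3 (4-ethynyl-1,2-bis(benzyloxy)benzene)
Conditions: K2CO3, MeOH, 0 °C → 25 °C, 12 h
Reagents that add atoms: 2, CC(=O)C(=[N+]=[N-])P(=O)(OC)OC (supplies the alkyne CH carbon)
Why: Seyferth–Gilbert homologation (Ohira–Bestmann variant) converts the aldehyde to the terminal alkyne under mild base, and the benzyl ethers are inert. No stereocentre is involved.

**Step 2**
Reactants: 1; 4 (ethyl 2-bromo-2-(diethoxyphosphoryl)acetate)
Product: 5 (ethyl (Z)-2-bromo-3-[3,4-bis(benzyloxy)phenyl]acrylate)
Conditions: NaH, THF, −78 → 0 °C, 3 h
Reagents that add atoms: 4, CCOC(=O)C(Br)P(=O)(OCC)OCC (supplies the C(Br)CO2Et unit)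
Why: Horner–Wadsworth–Emmons olefination with an α-bromophosphonoacetate gives mainly the Z-bromoacrylate, with Br cis to the aryl and CO2Et trans. Bromination of a cinnamate is avoided because the electron-rich arene would be ring-brominated. Any E isomer re-equilibrates under the photolysis in step 4.

**Step 3**
Reactants: 3; 5
Product: 6 (ethyl (E)-2-{[3,4-bis(benzyloxy)phenyl]ethynyl}-3-[3,4-bis(benzyloxy)phenyl]acrylate)
Conditions: Pd(PPh3)2Cl2 (3 mol%), CuI (5 mol%), Et3N, THF, 50 °C, 6 h
Reagents that add atoms: none
Why: Sonogashira coupling proceeds with retention of alkene geometry, so the alkynyl group ends up cis to the aryl, which is the geometry the next step needs.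

**Step 4**
Reactants: 6
Product: 7 (ethyl 4-[3,4-bis(benzyloxy)phenyl]-6,7-bis(benzyloxy)-2-naphthoate)
Conditions: hν (350 nm, Rayonet, Pyrex), MeCN (5 mM), N2, 25 °C, 3 h; then TsOH·H2O (10 mol%), 25 °C, 30 min
Reagents that add atoms: none (isomerisation)
Why: Proposed new method: photochemical hexa-1,3-dien-5-yne (dehydro-Hopf-type) 6π electrocyclisation using the cinnamate arene C=C as one diene alkene, with the arene as a dearomatised part of the triene. The new bond joins the arene C6′ (para to OBn, which favours the 6,7-pattern over the hindered C2′) to the alkyne terminus bearing the aryl group. The resulting strained cyclic allene (isonaphthalene) is tautomerised by acid, which protonates the allene's central carbon and loses H⁺ from C4a, and this restores the aromatic naphthalene. The closest known chemistry is Mallory-type photocyclisation of aryl-dienes, thermal Hopf cyclisation of enynes and isoaromatic-allene tautomerisation. No oxidant is needed, and the benzyl ethers do not absorb at 350 nm.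

**Step 5**
Reactants: 7
Product: 8 (4-[3,4-bis(benzyloxy)phenyl]-6,7-bis(benzyloxy)-2-naphthoic acid)
Conditions: LiOH·H2O, THF/MeOH/H2O (3:1:1), 50 °C, 6 h; then 1 M HCl
Reagents that add atoms: none
Why: Saponification of the ethyl ester leaves the benzyl ethers and the naphthalene untouched.

**Step 6**
Reactants: 9 (sodium (R)-danshensu); 10 (benzyl bromide)
Product: 11 (benzyl (R)-3-[3,4-bis(benzyloxy)phenyl]-2-hydroxypropanoate)
Conditions: BnBr (3.3 equiv), K2CO3 (3 equiv), TBAI (cat.), DMF, 40 °C, 12 h
Reagents that add atoms: 10, BrCc1ccccc1 (benzyl groups on the carboxylate and both phenols)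
Why: Williamson alkylation of the carboxylate and the phenoxides. K2CO3 is too weak to alkylate the secondary alcohol, so the free α-OH remains, and the (R) stereocentre is not involved and is retained from the purchased material.

**Step 7**
Reactants: 8; 11
Product: 12 (fully benzyl-protected eritrichin)
Conditions: EDC·HCl, DMAP (0.2 equiv), CH2Cl2/DMF (9:1), 0 °C → 25 °C, 12 h
Reagents that add atoms: none (EDC leaves as urea)
Why: Steglich esterification acylates the free secondary α-OH at oxygen, so the carbinol stereocentre keeps its (R) configuration, and the benzyl ester and ethers survive.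

**Step 8**
Reactants: 12
Product: 13 (eritrichin)
Conditions: H2 (1 atm), 10% Pd/C, THF/MeOH (1:1), 25 °C, 12 h
Reagents that add atoms: none
Why: Hydrogenolysis removes all seven benzyl groups (four on the naphthalene core and its aryl, two on the danshensate aryl, one benzyl ester) and leaves the aryl ester and the naphthalene intact. The α-acyloxy stereocentre is not benzylic at the cleaved C–O bonds, so it is not scrambled.

**Checks:**
- The skeleton is 2-CO2R, 4-aryl, 6,7-(OH)2 naphthalene, and the ester sits on the (R)-α-hydroxy acid.
- Step 4 is an isomerisation, so every atom is conserved.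
- The only stereocentre comes from **9**.

## Compound list
1 | 3,4-bis(benzyloxy)benzaldehyde | O=Cc1ccc(OCc2ccccc2)c(OCc2ccccc2)c1 | starting material
2 | Bestmann–Ohira reagent | CC(=O)C(=[N+]=[N-])P(=O)(OC)OC | starting material
3 | 4-ethynyl-1,2-bis(benzyloxy)benzene | C#Cc1ccc(OCc2ccccc2)c(OCc2ccccc2)c1 | intermediate
4 | ethyl 2-bromo-2-(diethoxyphosphoryl)acetate | CCOC(=O)C(Br)P(=O)(OCC)OCC | starting material
5 | ethyl (Z)-2-bromo-3-[3,4-bis(benzyloxy)phenyl]acrylate | CCOC(=O)/C(Br)=C/c1ccc(OCc2ccccc2)c(OCc2ccccc2)c1 | intermediate
6 | enyne ester | CCOC(=O)/C(C#Cc1ccc(OCc2ccccc2)c(OCc2ccccc2)c1)=C/c1ccc(OCc2ccccc2)c(OCc2ccccc2)c1 | intermediate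
7 | ethyl 4-aryl-6,7-bis(benzyloxy)-2-naphthoate | CCOC(=O)c1cc(-c2ccc(OCc3ccccc3)c(OCc3ccccc3)c2)c2cc(OCc3ccccc3)c(OCc3ccccc3)cc2c1 | intermediate
8 | naphthoic acid | O=C(O)c1cc(-c2ccc(OCc3ccccc3)c(OCc3ccccc3)c2)c2cc(OCc3ccccc3)c(OCc3ccccc3)cc2c1 | intermediate
9 | sodium (R)-danshensu | O[C@H](Cc1ccc(O)c(O)c1)C(=O)[O-].[Na+] | starting material
10 | benzyl bromide | BrCc1ccccc1 | starting material
11 | benzyl (R)-3-[3,4-bis(benzyloxy)phenyl]-2-hydroxypropanoate | O[C@H](Cc1ccc(OCc2ccccc2)c(OCc2ccccc2)c1)C(=O)OCc1ccccc1 | intermediate
12 | fully protected eritrichin | O=C(O[C@H](Cc1ccc(OCc2ccccc2)c(OCc2ccccc2)c1)C(=O)OCc1ccccc1)c1cc(-c2ccc(OCc3ccccc3)c(OCc3ccccc3)c2)c2cc(OCc3ccccc3)c(OCc3ccccc3)cc2c1 | intermediate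
13 | eritrichin | O=C(O[C@H](Cc1ccc(O)c(O)c1)C(=O)O)c1cc(-c2ccc(O)c(O)c2)c2cc(O)c(O)cc2c1 | target

## Totals
Total steps: 8. Longest linear sequence: 6 steps (1 → 5 → 6 → 7 → 8 → 12 → 13).

## Three steps most likely to fail
1. **Step 4 (proposed new photocyclisation).** The cyclic allene may be trapped, or the enyne may undergo only E/Z isomerisation or [2+2] chemistry.
   Fallback (known chemistry): build ester **7** by a Stobbe condensation of **1** with diethyl succinate, then Ac2O/NaOAc cyclisation to the 4-acetoxy-2-naphthoate. Follow with deacetylation, triflation and Suzuki coupling with 3,4-bis(benzyloxy)phenylboronic acid.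
2. **Step 7 (DMAP-mediated epimerisation of the α-acyloxy ester).**
   Fallback: change the bond-forming logic to SN2 inversion. Use L-DOPA (cheap, S) → (S)-2-bromo acid (NaNO2/HBr, retention) → benzyl ester with benzylated phenols. Then displace the bromide with the caesium carboxylate of **8** in DMF, which inverts to give (R) ester **12**.
3. **Step 8 (seven-fold hydrogenolysis with catechol products poisoning Pd or stalling).**
   Fallback: BCl3 with pentamethylbenzene as cation scavenger in CH2Cl2 at −78 °C, which cleaves the benzyl ethers by Lewis-acid dealkylation instead of by hydrogenolysis.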